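**Retrosynthetic overview**
- The last C–O bond and the last stereocentre (C4′ of the side chain) come from a catalyst-controlled γ-addition of angelic acid to the C3 hex-2-ynoate of the C9-silylated ketol, followed by desilylation.
- The ynoate comes from hex-2-ynoic acid and the 3α-alcohol; the C7 isopropenyl from a Pd-catalysed α-alkenylation with 2-bromopropene; the C9 oxygen from a Rubottom oxidation of the cis-decalone.
- The cis-decalone comes from hydrogenation of the Δ9-octal-8-one; the 3α-OH/4β-Me pair from hydroboration of a C3=C4 alkene made from the C4 ketone (Wittig, isomerisation).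
- Ring A is bought as 2-methylcyclohexane-1,3-dione; ring B is closed onto it in the first step by an organocatalytic Robinson annulation giving (S)-Wieland–Miescher ketone. No further ring is formed.

Assumptions: eremophilane numbering is used throughout (ring A = C1–C5 and C10, ring B = C5–C10; C5 quaternary, C10 ring-fusion CH, C8 the ring B carbonyl, β = face of the C5 methyl), and the (S)-phosphine catalyst of step 10 is taken to give the 4′R ester (if the sense is the reverse, its mirror image is used).

**Step 1**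
Reactants: 1 2-methylcyclohexane-1,3-dione; 2 but-3-en-2-one (methyl vinyl ketone)
Product: 4 (S)-Wieland–Miescher ketone, via triketone 3 (not isolated)
Conditions: Et3N (1 mol%), neat, rt; then N-tosyl-(Sa)-binam-L-prolinamide (2 mol%), PhCO2H (2.5 mol%), neat, rt; one recrystallisation
Reagents that add atoms: none
Why: Michael addition followed by an enamine-catalysed Hajos–Parrish–Eder–Sauer–Wiechert aldol condensation (asymmetric Robinson annulation) differentiates the two enantiotopic ring carbonyls and sets the quaternary C5 centre as S.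

**Step 2**
Reactants: 4 (S)-Wieland–Miescher ketone
Product: 5 (4aR)-4a-methyl-5-methylidene-4,4a,5,6,7,8-hexahydronaphthalen-2(3H)-one
Conditions: Ph3PCH3Br (1.3 equiv), KOtBu (1.25 equiv), toluene, 0 to 60 °C
Reagents that add atoms: methyltriphenylphosphonium bromide, C[P+](c1ccccc1)(c1ccccc1)c1ccccc1.[Br-]
Why: Wittig methylenation is expected to take only the saturated C4 ketone, because the vinylogous enone carbonyl is much less electrophilic and is partly held as its dienolate by the basic ylide.

**Step 3**
Reactants: 5 methylidene enone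
Product: 6 (4aR)-4a,5-dimethyl-4,4a,7,8-tetrahydronaphthalen-2(3H)-one
Conditions: RhCl3·3H2O (5 mol%), EtOH, 80 °C
Reagents that add atoms: none
Why: Rhodium hydride alkene isomerisation moves the exocyclic alkene to the more stable trisubstituted C3=C4 position (the only ring position open, since C5 is quaternary) and avoids the cationic conditions that could trigger a methyl shift from C5.

**Step 4**
Reactants: 6 dienone
Product: 7 C8 1,3-dioxolane of 6
Conditions: (TMSOCH2)2 (2 equiv), TMSOTf (5 mol%), CH2Cl2, −78 to −40 °C; pyridine quench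
Reagents that add atoms: 1,2-bis(trimethylsilyloxy)ethane, C[Si](C)(C)OCCO[Si](C)(C)C
Why: Noyori ketalisation under aprotic kinetic conditions masks the enone carbonyl against borane without moving C9=C10, so C10 stays planar for the next step.

**Step 5**
Reactants: 7 dienyl ketal
Product: 10 3α-hydroxy-4β,5β-dimethyl-Δ9-octalin-8-one, via alkylborane 8 (not isolated), via ketal alcohol 9 (not isolated)
Conditions: BH3·THF (1.1 equiv), THF, 0 °C; NaOH, H2O2, 0 °C to rt; then 1 M HCl, THF, rt
Reagents that add atoms: borane–tetrahydrofuran, [BH3-][O+]1CCCC1 (boron is lost again on oxidation); hydrogen peroxide, OO; water, O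
Why: Hydroboration–oxidation adds syn and anti-Markovnikov to C3=C4 from the α face opposite the C5 methyl, putting H on C4 (so C15 ends β, cis to C14) and OH on C3 (α), while C9=C10 is shielded by the spiro-ketal and C5 and inductively deactivated; acid then releases the enone.

**Step 6**
Reactants: 10 hydroxy enone
Product: 11 3α-hydroxy-4β,5β-dimethyl-10βH-decalin-8-one
Conditions: H2 (1 atm), 10% Pd/C, EtOH, trace Et3N, rt
Reagents that add atoms: none
Why: Heterogeneous hydrogenation of 4,5-cis-dimethyl-Δ9-octal-8-ones is the established way to the cis-fused (10βH) eremophilane decalones, so it sets C10 with H cis to the C5 methyl.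

**Step 7**
Reactants: 11 cis-decalone alcohol
Product: 16 9β-(tert-butyldimethylsilyloxy)-3α-hydroxy-4β,5β-dimethyl-10βH-decalin-8-one, via trimethylsilyl ether 12 (not isolated), via silyl enol ether 13 (not isolated), via silyloxy epoxide 14 (not isolated), via bis-silyl ketone 15 (not isolated)
Conditions: TMSOTf (1.05 equiv), Et3N, CH2Cl2, −78 °C; TBSOTf (1.3 equiv), −78 °C to rt; NaHCO3 wash; DMDO, acetone/CH2Cl2, −78 °C to rt; PPTS, MeOH, 0 °C
Reagents that add atoms: trimethylsilyl trifluoromethanesulfonate, C[Si](C)(C)OS(=O)(=O)C(F)(F)F (its silyl group is lost again in the last operation); tert-butyldimethylsilyl trifluoromethanesulfonate, CC(C)(C)[Si](C)(C)OS(=O)(=O)C(F)(F)F; dimethyldioxirane, CC1(C)OO1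
Why: A cis-fused ketone of this type enolises toward the ring fusion (C8=C9, as 5β-3-keto steroids do), and Rubottom oxidation (epoxidation on the convex β face, then 1,4-silyl shift) sets C9 and leaves its oxygen silylated, while the transient C3 trimethylsilyl ether is removed by mild methanolysis so that only C3–OH is free.

**Step 8**
Reactants: 16 silyloxy ketone; 17 2-bromopropene
Product: 18 9β-(tert-butyldimethylsilyloxy)-3α-hydroxy-10βH-eremophil-11-en-8-one
Conditions: LiN(SiMe3)2 (3.3 equiv), THF, −78 °C; 17 (1.5 equiv), Pd2(dba)3 (2.5 mol%), P(t-Bu)3·HBF4 (6 mol%), −78 °C to rt; AcOH, −78 °C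
Reagents that add atoms: none
Why: Palladium-catalysed α-alkenylation of the kinetic lithium enolate (only the C7 methylene is open, C9 carries the silyloxy group) joins C7 to the isopropenyl unit; the cold acid quench protonates the product dienolate at C7 to give the β,γ-enone, and the epimerisable C7 centre settles in the equatorial 7β form.

**Step 9**
Reactants: 18 isopropenyl ketone alcohol; 19 hex-2-ynoic acid
Product: 20 9β-(tert-butyldimethylsilyloxy)-8-oxo-10βH-eremophil-11-en-3α-yl hex-2-ynoate
Conditions: DIC (1.6 equiv), DMAP (10 mol%), CH2Cl2, −20 to 0 °C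
Reagents that add atoms: none
Why: Steglich esterification acylates the only free hydroxyl (C3, retention), since the C9 oxygen is silylated.

**Step 10**
Reactants: 20 ynoate; 21 angelic acid [(Z)-2-methylbut-2-enoic acid]
Product: 23 target CNP0190706.1, via silyl ether 22 (not isolated)
Conditions: (S)-SITCP [spirobiindane-based P-phenyl phosphepine] (10 mol%), 21 (2 equiv), toluene, 50 °C; then HF·pyridine, THF, pyridine, 0 °C
Reagents that add atoms: none
Why: Proposed new method: an enantioselective phosphine-catalysed γ-addition of a carboxylic acid to a γ-alkyl 2-alkynoate, in which the chiral phosphine adds to C3′ of the ynoate, proton shuttling by angelic acid turns the adduct into a vinylphosphonium electrophile, angelate attacks the γ-carbon (C4′) within the chiral ion pair to set 4′R, and proton transfer with loss of the phosphine releases the (E)-γ-acyloxy enoate; the closest known reactions are the triphenylphosphine-catalysed racemic γ-addition of carboxylic acids to 2-alkynoates and the chiral-phosphepine-catalysed γ-additions of nitrogen, sulfur, carbon and alcohol nucleophiles, none of which has been shown for a carboxylic acid on a γ-alkyl ynoate of a complex alcohol; the substrate stereocentres are remote, so the catalyst decides the configuration, and HF·pyridine then removes the silyl group in the same flask.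

**Compound list**
1 | 2-methylcyclohexane-1,3-dione | CC1C(=O)CCCC1=O | starting material
2 | but-3-en-2-one (methyl vinyl ketone) | C=CC(C)=O | starting material
3 | 2-methyl-2-(3-oxobutyl)cyclohexane-1,3-dione (triketone) | CC(=O)CCC1(C)C(=O)CCCC1=O | intermediate (not isolated)
4 | (S)-Wieland–Miescher ketone, (8aS)-8a-methyl-3,4,8,8a-tetrahydronaphthalene-1,6(2H,7H)-dione | O=C1C=C2CCCC(=O)[C@@]2(C)CC1 | intermediate
5 | (4aR)-4a-methyl-5-methylidene-4,4a,5,6,7,8-hexahydronaphthalen-2(3H)-one | O=C1C=C2CCCC(=C)[C@@]2(C)CC1 | intermediate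
6 | (4aR)-4a,5-dimethyl-4,4a,7,8-tetrahydronaphthalen-2(3H)-one (C3=C4 and C9=C10 dien-8-one) | O=C1C=C2CCC=C(C)[C@@]2(C)CC1 | intermediate
7 | C8 1,3-dioxolane of 6 (C3=C4 and C9=C10 kept) | O1CCOC12C=C3CCC=C(C)[C@@]3(C)CC2 | intermediate
8 | 3α-boryl-4β,5β-dimethyl-Δ9 C8 dioxolane (monoalkylborane) | O1CCOC12C=C3CC[C@@H](B)[C@H](C)[C@@]3(C)CC2 | intermediate (not isolated)
9 | 3α-hydroxy-4β,5β-dimethyl-Δ9 C8 dioxolane | O1CCOC12C=C3CC[C@@H](O)[C@H](C)[C@@]3(C)CC2 | intermediate (not isolated)
10 | 3α-hydroxy-4β,5β-dimethyl-Δ9-octalin-8-one, (4aR,5R,6R)-6-hydroxy-4a,5-dimethyl-4,4a,5,6,7,8-hexahydronaphthalen-2(3H)-one | O=C1C=C2CC[C@@H](O)[C@H](C)[C@@]2(C)CC1 | intermediate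
11 | 3α-hydroxy-4β,5β-dimethyl-10βH-decalin-8-one (cis-fused) | C1C[C@@]2(C)[C@H](CC[C@@H](O)[C@@H]2C)CC1=O | intermediate
12 | 3-O-trimethylsilyl ether of 11 | C1C[C@@]2(C)[C@H](CC[C@@H](O[Si](C)(C)C)[C@@H]2C)CC1=O | intermediate (not isolated)
13 | C8=C9 tert-butyldimethylsilyl enol ether of 12 | C1C[C@@]2(C)[C@H](CC[C@@H](O[Si](C)(C)C)[C@@H]2C)C=C1O[Si](C)(C)C(C)(C)C | intermediate (not isolated)
14 | 8β,9β-epoxide of 13 (8-silyloxy oxirane) | C1C[C@@]2(C)[C@H](CC[C@@H](O[Si](C)(C)C)[C@@H]2C)[C@H]3O[C@@]13O[Si](C)(C)C(C)(C)C | intermediate (not isolated)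
15 | 9β-(tert-butyldimethylsilyloxy)-3α-(trimethylsilyloxy)-4β,5β-dimethyl-10βH-decalin-8-one | C1C[C@@]2(C)[C@H](CC[C@@H](O[Si](C)(C)C)[C@@H]2C)[C@@H](O[Si](C)(C)C(C)(C)C)C1=O | intermediate (not isolated)
16 | 9β-(tert-butyldimethylsilyloxy)-3α-hydroxy-4β,5β-dimethyl-10βH-decalin-8-one | C1C[C@@]2(C)[C@H](CC[C@@H](O)[C@@H]2C)[C@@H](O[Si](C)(C)C(C)(C)C)C1=O | intermediate
17 | 2-bromopropene | CC(Br)=C | starting material
18 | 9β-(tert-butyldimethylsilyloxy)-3α-hydroxy-10βH-eremophil-11-en-8-one (7β-isopropenyl) | C=C(C)[C@H]1C[C@@]2(C)[C@H](CC[C@@H](O)[C@@H]2C)[C@@H](O[Si](C)(C)C(C)(C)C)C1=O | intermediate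
19 | hex-2-ynoic acid | CCCC#CC(=O)O | starting material
20 | 9β-(tert-butyldimethylsilyloxy)-8-oxo-10βH-eremophil-11-en-3α-yl hex-2-ynoate | C=C(C)[C@H]1C[C@@]2(C)[C@H](CC[C@@H](OC(=O)C#CCCC)[C@@H]2C)[C@@H](O[Si](C)(C)C(C)(C)C)C1=O | intermediate
21 | angelic acid, (Z)-2-methylbut-2-enoic acid | C/C=C(/C)C(=O)O | starting material
22 | 9-O-tert-butyldimethylsilyl ether of the target | C=C(C)[C@H]1C[C@@]2(C)[C@H](CC[C@@H](OC(=O)/C=C/[C@@H](CC)OC(=O)/C(C)=C\C)[C@@H]2C)[C@@H](O[Si](C)(C)C(C)(C)C)C1=O | intermediate (not isolated)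
23 | (3R,4R,5R,7R,9R,10S)-9-hydroxy-8-oxoeremophil-11-en-3-yl (2E,4R)-4-[(Z)-2-methylbut-2-enoyloxy]hex-2-enoate (CNP0190706.1) | C=C(C)[C@H]1C[C@@]2(C)[C@H](CC[C@@H](OC(=O)/C=C/[C@@H](CC)OC(=O)/C(C)=C\C)[C@@H]2C)[C@@H](O)C1=O | target

**Step count and risks**
Total steps: 10. Longest linear sequence: 10 (compounds 17, 19 and 21 are bought).

The three steps most likely to fail:

Step 5 (borane must pick C3=C4 over the ketal-flanked C9=C10).

Step 8 (hindered enolate coupling; the β,γ-enone can slip into conjugation). The fallback sets out from ketone 16 and returns at ynoate 20. LiN(iPr)2 (2.2 equiv, THF, −78 °C) and acetone give the aldol adduct 7β-(2-hydroxypropan-2-yl) ketone F1. The secondary C3 hydroxyl (not the tertiary one) is esterified with 19 as in step 9 to give hydroxy ynoate F2. Dehydration of the tertiary alcohol toward a methyl group (Burgess reagent, or SOCl2/pyridine at −20 °C) gives 20; any conjugated isopropylidene isomer is removed by chromatography.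

Step 10 (the proposed new step; rate, γ-selectivity and enantiocontrol with a carboxylate nucleophile are unproven). The fallback uses known chemistry, sets out from alcohol 18 and returns at silyl ether 22. (R)-Pent-1-en-3-ol (C=C[C@@H](CC)O, bought or obtained by lipase resolution of the racemate) is acylated with the 2,4,6-trichlorobenzoyl mixed anhydride of 21 (toluene, 80 °C, no DMAP, to keep the Z geometry) to give (R)-pent-1-en-3-yl angelate F3. Cross-metathesis with acrylic acid (second-generation Hoveyda–Grubbs catalyst, CH2Cl2, 40 °C) gives (2E,4R)-4-(angeloyloxy)hex-2-enoic acid F4. Carbodiimide esterification of 18 with F4 gives 22, which is desilylated with HF·pyridine as in step 10.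

**Further compounds**
F1 | step 8 | 9β-(tert-butyldimethylsilyloxy)-3α-hydroxy-7β-(2-hydroxypropan-2-yl)-4β,5β-dimethyl-10βH-decalin-8-one | CC(C)(O)[C@H]1C[C@@]2(C)[C@H](CC[C@@H](O)[C@@H]2C)[C@@H](O[Si](C)(C)C(C)(C)C)C1=O
F2 | step 8 | 3-O-hex-2-ynoyl ester of F1 | CC(C)(O)[C@H]1C[C@@]2(C)[C@H](CC[C@@H](OC(=O)C#CCCC)[C@@H]2C)[C@@H](O[Si](C)(C)C(C)(C)C)C1=O
F3 | step 10 | (R)-pent-1-en-3-yl (Z)-2-methylbut-2-enoate | C=C[C@@H](CC)OC(=O)/C(C)=C\C
F4 | step 10 | (2E,4R)-4-[(Z)-2-methylbut-2-enoyloxy]hex-2-enoic acid | OC(=O)/C=C/[C@@H](CC)OC(=O)/C(C)=C\C
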